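## Retrosynthetic overview

1. Rings: the tetrahydrofuran ring is bought as 2,5-dihydrofuran 1. A cyclopropane is fused onto it (dibromide 2), its two bromines are exchanged for aryl (from boronate 3, via 4–6) and OH to give meso cyclopropanol 7, and the cyclopropane is then cut open again; no other ring is built.
2. Key disconnection: the bond from ring carbon C4 to the benzylic CH2. It is formed from 7 and benzyl chloride 8 through a palladium homoenolate, in which the β-carbon of the aryl ketone acts as the nucleophile toward the benzylic electrophile. The cis-fused cyclopropane forces the cis ring relationship and a chiral ligand picks one of two enantiotopic C–C bonds, giving ketone 9.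
3. Carbinol centre: catalyst-controlled reduction of 9 gives 10.
4. End: hydrogenolysis of both aryl benzyl ethers gives target 11.

Assumption: boronate 3 and benzyl chloride 8 are bought as catalogue compounds; their commercial availability is taken as given.

## Route

Step 1
Reactants: 1 2,5-dihydrofuran
Product: 2 (1R,5S)-6,6-dibromo-3-oxabicyclo[3.1.0]hexane
Conditions: CHBr3, 50% aq. NaOH, BnEt3NCl (cat.), CH2Cl2, 0 °C to rt
Reagents that add atoms: bromoform, BrC(Br)Br
Why: Makosza phase-transfer dibromocarbene cyclopropanation; [2+1] addition to the cis alkene gives the necessarily cis-fused, meso dibromocyclopropane.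

Step 2
Reactants: 2 (1R,5S)-6,6-dibromo-3-oxabicyclo[3.1.0]hexane; 3 2-[3-(benzyloxy)-4-methoxyphenyl]-4,4,5,5-tetramethyl-1,3,2-dioxaborolane
Product: 7 (1R,5S)-6-[3-(benzyloxy)-4-methoxyphenyl]-3-oxabicyclo[3.1.0]hexan-6-ol, via lithium carbenoid 4 (not isolated), via boronate complex 5 (not isolated), via cyclopropyl boronate 6 (not isolated)
Conditions: n-BuLi, THF–Et2O, −100 °C; then 3, −100 °C to rt; then NaBO3·4H2O, THF–H2O, rt
Reagents that add atoms: sodium perborate tetrahydrate, [Na+].[O-]OB=O.O.O.O.O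
Why: Bromine–lithium exchange gives a bromo-lithium carbenoid that adds to the boronic ester, and a Matteson-type 1,2-metallate shift of the aryl group with loss of bromide followed by C–B oxidation (the known route from gem-dibromocyclopropanes to cyclopropanols) gives the tertiary cyclopropanol; C6 later becomes the carbonyl carbon, so its configuration does not matter, and the cis ring fusion is untouched.

Step 3
Reactants: 7 (1R,5S)-6-[3-(benzyloxy)-4-methoxyphenyl]-3-oxabicyclo[3.1.0]hexan-6-ol; 8 3-(benzyloxy)-4-methoxybenzyl chloride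
Product: 9 [3-(benzyloxy)-4-methoxyphenyl]{(3S,4R)-4-[3-(benzyloxy)-4-methoxybenzyl]tetrahydrofuran-3-yl}methanone
Conditions: Pd2(dba)3 (2.5 mol%), tBu-PHOX (6 mol%), Cs2CO3, toluene, 50 °C
Reagents that add atoms: none
Why: Proposed new method: zerovalent palladium inserts into the C–Cl bond of 8, the caesium alkoxide of 7 binds the resulting divalent benzylpalladium, and strain-driven β-carbon elimination with retention cuts one of the two enantiotopic cyclopropane C–C bonds (selected by the chiral hemilabile P,N ligand) to give an O-chelated palladium homoenolate; its C(sp3)–C(sp3) reductive elimination, again with retention, places the benzyl group on the ring face that still carries the aroyl group, so the cis relationship and the (3S,4R) configuration are set in one event (the ligand hand that gives (3S,4R) is kept after the first run); the closest known reactions are the palladium-catalysed cross-coupling of cyclopropanol-derived ketone homoenolates with benzyl chlorides and the enantioselective palladium-catalysed ring-opening coupling of prochiral tert-cyclobutanols by β-carbon elimination.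

Step 4
Reactants: 9 [3-(benzyloxy)-4-methoxyphenyl]{(3S,4R)-4-[3-(benzyloxy)-4-methoxybenzyl]tetrahydrofuran-3-yl}methanone
Product: 10 (S)-[3-(benzyloxy)-4-methoxyphenyl]{(3S,4R)-4-[3-(benzyloxy)-4-methoxybenzyl]tetrahydrofuran-3-yl}methanol
Conditions: 2-methyl-CBS-oxazaborolidine (C18H20BNO, 20 mol%, used as whichever enantiomer delivers 10), BH3·SMe2, THF, −30 °C; aqueous work-up
Reagents that add atoms: none
Why: Corey–Bakshi–Shibata reduction: the oxazaborolidine–borane complex delivers hydride to the ketone face that gives the (S)-carbinol (aryl as the large group) under non-basic conditions that do not epimerise the cis C3 centre; catalyst control is needed because the substrate's own Felkin preference points to the (R)-epimer.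

Step 5
Reactants: 10 (S)-[3-(benzyloxy)-4-methoxyphenyl]{(3S,4R)-4-[3-(benzyloxy)-4-methoxybenzyl]tetrahydrofuran-3-yl}methanol
Product: 11 (S)-(3-hydroxy-4-methoxyphenyl)[(3S,4R)-4-(3-hydroxy-4-methoxybenzyl)tetrahydrofuran-3-yl]methanol
Conditions: H2 (1 atm), 10% Pd/C, EtOAc–EtOH, rt
Reagents that add atoms: none
Why: Palladium-catalysed hydrogenolysis of the two aryl benzyl ethers under neutral conditions is faster than cleavage of the secondary benzylic C–OH bond and frees both phenols without touching the three stereocentres.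

## Compound list

1 | 2,5-dihydrofuran | C1=CCOC1 | starting material
2 | (1R,5S)-6,6-dibromo-3-oxabicyclo[3.1.0]hexane (meso, cis-fused) | BrC1(Br)[C@@H]2COC[C@H]12 | intermediate
3 | 2-[3-(benzyloxy)-4-methoxyphenyl]-4,4,5,5-tetramethyl-1,3,2-dioxaborolane | COc1ccc(cc1OCc1ccccc1)B1OC(C)(C)C(C)(C)O1 | starting material
4 | [(1R,5S)-6-bromo-3-oxabicyclo[3.1.0]hexan-6-yl]lithium (C6 configuration not controlled) | [Li]C1(Br)[C@@H]2COC[C@H]12 | intermediate (not isolated)
5 | lithium [3-(benzyloxy)-4-methoxyphenyl][(1R,5S)-6-bromo-3-oxabicyclo[3.1.0]hexan-6-yl](pinacolato)borate | [Li+].BrC1([C@@H]2COC[C@H]12)[B-]3(OC(C)(C)C(C)(C)O3)c4ccc(OC)c(OCc5ccccc5)c4 | intermediate (not isolated)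
6 | 2-{(1R,5S)-6-[3-(benzyloxy)-4-methoxyphenyl]-3-oxabicyclo[3.1.0]hexan-6-yl}-4,4,5,5-tetramethyl-1,3,2-dioxaborolane | COc1ccc(cc1OCc1ccccc1)C3([C@@H]4COC[C@H]34)B5OC(C)(C)C(C)(C)O5 | intermediate (not isolated)
7 | (1R,5S)-6-[3-(benzyloxy)-4-methoxyphenyl]-3-oxabicyclo[3.1.0]hexan-6-ol (meso; C6 epimer immaterial) | COc1ccc(cc1OCc1ccccc1)C3(O)[C@@H]4COC[C@H]34 | intermediate
8 | 3-(benzyloxy)-4-methoxybenzyl chloride | COc1ccc(CCl)cc1OCc1ccccc1 | starting material
9 | [3-(benzyloxy)-4-methoxyphenyl]{(3S,4R)-4-[3-(benzyloxy)-4-methoxybenzyl]tetrahydrofuran-3-yl}methanone (ring substituents cis) | COc1ccc(C[C@H]2COC[C@H]2C(=O)c2ccc(OC)c(OCc3ccccc3)c2)cc1OCc1ccccc1 | intermediate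
10 | (S)-[3-(benzyloxy)-4-methoxyphenyl]{(3S,4R)-4-[3-(benzyloxy)-4-methoxybenzyl]tetrahydrofuran-3-yl}methanol | COc1ccc(C[C@H]2COC[C@H]2[C@H](O)c2ccc(OC)c(OCc3ccccc3)c2)cc1OCc1ccccc1 | intermediate
11 | (S)-(3-hydroxy-4-methoxyphenyl)[(3S,4R)-4-(3-hydroxy-4-methoxybenzyl)tetrahydrofuran-3-yl]methanol (CNP0108210.1) | COc1ccc(C[C@H]2COC[C@H]2[C@H](O)c2ccc(OC)c(O)c2)cc1O | target

## Step count and risks

Total step count: 5. Longest linear sequence: 5 (1 → 2 → 7 → 9 → 10 → 11).

The three steps most likely to fail are steps 3, 4 and 5.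

Step 3 is the main risk. The coupling is untested at a secondary, ring-bound homoenolate carbon; β-hydride elimination, low enantioselectivity, and base-induced epimerisation of 9 to the trans ketone are the failure modes. The fallback sets out from 8 and returns at 9, and replaces the cyclopropanol opening by asymmetric hydrogenation of a tetrasubstituted alkene:
- 8 is inserted with zinc dust and LiCl in THF to give [3-(benzyloxy)-4-methoxybenzyl]zinc chloride F1.
- Commercial methyl 4-oxotetrahydrofuran-3-carboxylate is triflated (Tf2O, iPr2NEt, CH2Cl2, −78 °C) to methyl 4-{[(trifluoromethyl)sulfonyl]oxy}-2,5-dihydrofuran-3-carboxylate F2.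
- Negishi coupling of the two (Pd(PPh3)4, THF) gives methyl 4-[3-(benzyloxy)-4-methoxybenzyl]-2,5-dihydrofuran-3-carboxylate F3.
- LiOH gives 4-[3-(benzyloxy)-4-methoxybenzyl]-2,5-dihydrofuran-3-carboxylic acid F4.
- Syn hydrogenation with Ru(OAc)2[(R)-BINAP] (H2 50 atm, MeOH; the BINAP hand that gives the wanted enantiomer is used) gives cis acid (3S,4R)-4-[3-(benzyloxy)-4-methoxybenzyl]tetrahydrofuran-3-carboxylic acid F5.
- EDC and MeNHOMe·HCl give (3S,4R)-4-[3-(benzyloxy)-4-methoxybenzyl]-N-methoxy-N-methyltetrahydrofuran-3-carboxamide F6.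
- [3-(benzyloxy)-4-methoxyphenyl]magnesium bromide F7 (from commercial 2-(benzyloxy)-4-bromo-1-methoxybenzene and Mg) adds to F6 at −20 °C to give ketone 9.

Step 4 may give a poor diastereomer ratio because catalyst and substrate preferences are mismatched. The fallback sets out from 9 and returns at 10, and uses the substrate bias followed by inversion:
- L-Selectride (THF, −78 °C) reduces 9 along its Felkin preference to (R)-[3-(benzyloxy)-4-methoxyphenyl]{(3S,4R)-4-[3-(benzyloxy)-4-methoxybenzyl]tetrahydrofuran-3-yl}methanol F8.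
- Mitsunobu inversion (PPh3, DIAD, 4-nitrobenzoic acid, THF, 0 °C) gives (S)-[3-(benzyloxy)-4-methoxyphenyl]{(3S,4R)-4-[3-(benzyloxy)-4-methoxybenzyl]tetrahydrofuran-3-yl}methyl 4-nitrobenzoate F9.
- K2CO3 in MeOH releases 10.

Step 5 may over-reduce: the electron-rich benzylic hydroxyl can be lost by hydrogenolysis. The fallback sets out from 9 and returns at 11, and reverses the order so that no benzylic alcohol is exposed to hydrogen:
- 9 is debenzylated first (H2, 10% Pd/C, EtOAc) to (3-hydroxy-4-methoxyphenyl)[(3S,4R)-4-(3-hydroxy-4-methoxybenzyl)tetrahydrofuran-3-yl]methanone F10.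
- F10 is then reduced with the same oxazaborolidine (the enantiomer that delivers the (S)-carbinol) and extra BH3·SMe2 (the phenols are held as aryloxyboranes until work-up) to give 11 directly.

Further compounds
F1 | step 3 | [3-(benzyloxy)-4-methoxybenzyl]zinc chloride | COc1ccc(C[Zn]Cl)cc1OCc1ccccc1
F2 | step 3 | methyl 4-{[(trifluoromethyl)sulfonyl]oxy}-2,5-dihydrofuran-3-carboxylate | COC(=O)C1=C(OS(=O)(=O)C(F)(F)F)COC1
F3 | step 3 | methyl 4-[3-(benzyloxy)-4-methoxybenzyl]-2,5-dihydrofuran-3-carboxylate | COC(=O)C1=C(Cc2ccc(OC)c(OCc3ccccc3)c2)COC1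
F4 | step 3 | 4-[3-(benzyloxy)-4-methoxybenzyl]-2,5-dihydrofuran-3-carboxylic acid | OC(=O)C1=C(Cc2ccc(OC)c(OCc3ccccc3)c2)COC1
F5 | step 3 | (3S,4R)-4-[3-(benzyloxy)-4-methoxybenzyl]tetrahydrofuran-3-carboxylic acid | COc1ccc(C[C@H]2COC[C@H]2C(O)=O)cc1OCc1ccccc1
F6 | step 3 | (3S,4R)-4-[3-(benzyloxy)-4-methoxybenzyl]-N-methoxy-N-methyltetrahydrofuran-3-carboxamide | COc1ccc(C[C@H]2COC[C@H]2C(=O)N(C)OC)cc1OCc1ccccc1
F7 | step 3 | [3-(benzyloxy)-4-methoxyphenyl]magnesium bromide | COc1ccc([Mg]Br)cc1OCc1ccccc1
F8 | step 4 | (R)-[3-(benzyloxy)-4-methoxyphenyl]{(3S,4R)-4-[3-(benzyloxy)-4-methoxybenzyl]tetrahydrofuran-3-yl}methanol | COc1ccc(C[C@H]2COC[C@H]2[C@@H](O)c2ccc(OC)c(OCc3ccccc3)c2)cc1OCc1ccccc1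
F9 | step 4 | (S)-[3-(benzyloxy)-4-methoxyphenyl]{(3S,4R)-4-[3-(benzyloxy)-4-methoxybenzyl]tetrahydrofuran-3-yl}methyl 4-nitrobenzoate | COc1ccc(C[C@H]2COC[C@H]2[C@H](OC(=O)c2ccc(cc2)[N+](=O)[O-])c2ccc(OC)c(OCc3ccccc3)c2)cc1OCc1ccccc1
F10 | step 5 | (3-hydroxy-4-methoxyphenyl)[(3S,4R)-4-(3-hydroxy-4-methoxybenzyl)tetrahydrofuran-3-yl]methanone | COc1ccc(C[C@H]2COC[C@H]2C(=O)c2ccc(OC)c(O)c2)cc1O
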